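**Compound numbers used throughout**

1 2,6-dimethoxybenzene-1,4-diol · 2 4-(benzyloxy)-2,6-dimethoxyphenol · 3 methyl 4-fluorobenzoate · 4 diaryl ether ester · 5 4-methoxy-6-methyl-2H-pyran-2-one · 6 6-acetonyl pyrone · 7 pyrone-masked polyketone (key-step precursor) · 8 ring-opened enoate (not isolated) · 9 2,6-dihydroxyaryl 1,3-diketone (key-step product) · 10 benzyl-protected flavone · 11 symmetric phenol · 12 boron chelate (not isolated) · 13 ortho-hydroxyacetophenone · 14 enaminone (not isolated) · 15 chromone · 16 [4-(benzyloxy)phenyl]boronic acid · 17 protected (2S)-flavanone · 18 target. Full names and SMILES are in the list after the steps.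

## Analysis of the target

CNP0202121.1 (18) is an ether-linked biflavonoid. A flavone unit (rings A, C and B; 5-OH, 7-OMe) is bound through the para oxygen of its ring B (O4') to C6 of a flavanone unit that carries 5-OH, 7-OMe and a 4-hydroxyphenyl group at C2. The only stereocentre is C2 of the flavanone, of S configuration (priorities O1 > aryl > C3 > H), so no second centre can relay to it and a catalyst has to set it. This centre is benzylic, bears the ring oxygen and lies beta to the C4 ketone: base opens the ring to the chalcone and recloses it without control, and a strong Lewis acid can ionise C2–O1, so it must be made late and kept away from base. Other sensitive features are three phenols (two chelated to C4=O groups), the gamma-pyrone of the flavone, and a diaryl ether oxygen crowded between O5 and O7 of the flavanone. The difficulty is differentiation: both A rings are phloroglucinol-derived, each with one free peri hydroxyl and one methyl ether, and the bridge must end at C6, not C8, of the flavanone. The strategy rests on ring A of the flavone unit. C5 (OH), C7 (OMe) and C8a (O1) are mutually meta and C4a carries the C4 acyl carbon between C5 and C8a, which is the pattern of a polyketide chain folded by a Claisen condensation. The C7 methoxy group maps onto the C4 methoxy group of a 4-methoxy-2-pyrone, whose lactone carbonyl becomes C5. A second useful feature is that the flavanone A ring can be grown on a phenol with two equivalent ortho carbons, so the C6 attachment follows from symmetry.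

## Retrosynthetic reasoning

**18 ⇒ 17.** The last hydroxyls set free are O5 of the flavanone (a methyl ether in 17) and O4' of its ring B (a benzyl ether in 17). Keeping O5 methylated to the end fixes the site of the bridge: with only one free hydroxyl next to the acyl carbon, the heterocycle can close in one direction only, which puts the aryloxy group at C6. The forward step must cleave only the methyl group peri to C4=O (chelation-directed, with a boron trihalide) and the benzyl group, and leave both C7 methoxy groups and C2 untouched.

**17 ⇒ 15 + 16.** The C2–C1' bond of the flavanone is cut, giving chromone 15 and boronic acid 16. This sets the stereocentre in a C–C bond formation under near-neutral conditions, as the last skeletal bond of the route. It is preferred to closing a chalcone, which would need control of an oxa-Michael addition that runs by itself. The forward reaction needs a chiral rhodium catalyst to choose one face of C2=C3 of 15 and to ignore the 2-aryl-substituted enone of the flavone unit.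

**15 ⇒ 13 (via 14) ⇒ 11.** C2 of chromone 15 is a one-carbon unit at the formate oxidation level, condensed onto the acetyl methyl group of 13 and closed by the single free ortho hydroxyl. Acetophenone 13 comes from phenol 11 by C-acetylation ortho to the hydroxyl. The hydroxyl-bearing ring of 11 is symmetric, so only one acetophenone can form. In it the directing hydroxyl becomes O1, the methoxy group next to the acetyl becomes O5-methyl, and the bridge oxygen is at C6.

**11 ⇒ 10.** The free phenol of 11 is carried as a benzyl ether through the basic and acidic steps that build the flavone. Hydrogenolysis removes it without touching the gamma-pyrone.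

**10 ⇒ 9.** Ring C of the flavone is opened at O1–C2 to the 2,6-dihydroxyaryl 1,3-diketone 9. Its two phenols are equivalent, so acid-catalysed cyclodehydration has no regiochemical choice and leaves the other hydroxyl as the chelated 5-OH.

**9 ⇒ 7 (via 8), the key disconnection.** The C4a–C5 bond of flavone ring A is cut. The ring unfolds to a 3,5,7,9-tetraoxo ester chain whose first two carbonyl groups are masked as the 4-methoxy-2-pyrone of 7. The C7 methoxy group is therefore already in place in commercial 5 and no phenol has to be methylated selectively. The forward reaction has to open the lactone, fold the chain by Claisen rather than aldol condensation, and aromatise.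

**7 ⇒ 6 + 4.** The bond between the aryl ketone carbon (flavone C2) and its alpha carbon (flavone C3) is cut so that the carbanion sits on the pyrone half (the dianion of 6, reacting at its terminal methyl group). The electrophile, ester 4, has no alpha hydrogen. The reverse polarity, a ketone enolate on the aryl half and an acyl donor on the pyrone half, was rejected. The methylene of such a donor, flanked by the pyrone and the activated carbonyl, is far more acidic than the ketone, so proton transfer would outrun acylation.

**6 ⇒ 5.** The acetonyl side chain is made by acetylating the C6-methyl anion of 5 with an N-methoxy-N-methyl amide. Its chelated tetrahedral adduct keeps the more acidic ketone 6 hidden until work-up.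

**4 ⇒ 2 + 3, and 2 ⇒ 1.** The diaryl ether is cut on the side of the benzoate ring, where a para ester activates fluoride displacement by the crowded phenoxide of 2. Phenol 2 comes from hydroquinone 1 by benzylation of the unhindered, more acidic hydroxyl; the hydroxyl between the two methoxy groups is left free for the ether formation.

## Alternatives that were turned down

**Alternative 1: Friedel–Crafts closure of a chiral beta-aryloxy acid.** The flavanone is cut at C4–C4a. The open-chain acid A2, with the S centre already present as an aryl alkyl ether, would be activated and would acylate the ring carbon ortho to the ether oxygen, giving A1 (flavone 5-O-benzyl, flavanone 5-O-methyl, 4'-O-acetyl).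
- For: the stereocentre comes from a simple chiral benzylic alcohol, so no asymmetric catalyst has to accept a large polyoxygenated substrate; here it is stronger than the chosen route. The acylation site is unambiguous because the phenol ring is symmetric, and the ring is very electron-rich.
- Against: the stereocentre must first survive an etherification at a para-oxygenated benzylic carbon, which is prone to ionisation. It must then survive an acyl cation or mixed anhydride beta to the aryloxy group. Both loss of the phenol by elimination to a cinnamoyl species and reclosure through a benzylic cation would scramble C2. The 4'-O-acetyl group is needed only to damp that cation, and A1 still carries three different protecting groups.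
- Comparison: both routes end in a 5-O-methyl flavanone. The chosen route forms C2 under neutral aqueous conditions and exposes it only to one cold dealkylation, with two protecting groups removed in one step.

**Alternative 2: aryloxy-pyrone folding builds ring A of the flavanone.** The same magnesium alkoxide folding is applied to the other unit. Pyrone A4, bearing the whole flavone as a 3-aryloxy substituent and a cinnamoyl-type side chain, would be opened and closed at C4a–C5 to chalcone A3.
- For: it is more convergent than the chosen route, because ring A, the bridge and the chalcone chain arrive in one operation.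
- Against: a 3-aryloxy-4-methoxy-2-pyrone with a hindered flavonyl ether has no short preparation. The enone of A4 invites conjugate addition of alkoxide, and the flavone must survive the base. Above all, A3 is an unsymmetrical 2',6'-dihydroxychalcone: it can close through either hydroxyl (6- or 8-linked flavanone) and does so spontaneously and without facial control. The stereocentre would then depend on chalcone isomerase accepting a bulky unnatural substrate faster than the background reaction.
- Comparison: the chosen route uses the same folding where its product (9) is symmetric and achiral, and pays for this with more steps on the flavanone side.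

**Alternative 3: aryne insertion into an arylpropiolic acid builds the flavone.** Ring C of the flavone is cut at C4–C4a and O1–C8a. A fluoride source would release aryne A6 from an ortho-silylaryl triflate. The carboxylate of acid A7 would add at the aryne carbon remote from the benzyloxy group, the aryl anion would take the acyl group, and the ortho-hydroxyaryl ynone would close to flavone A5.
- For: three bonds form in one pot under mild, nearly neutral conditions, and there is no aldol-type misfolding to fear; on bond count per step it is stronger than the chosen key step. The alkoxy group of A6 directs the oxygen nucleophile to the correct carbon.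
- Against: the acyl transfer must beat simple O-arylation and protonation, at an aryl anion crowded by the benzyloxy group. The silylaryl triflate with a 3,5-dioxygenated ring is a multistep compound, and A5 (the 5-O-benzyl ether of 10) needs an extra deprotection at O5.
- Comparison: the chosen route starts from the cheap pyrone 5 with the C7 methoxy group in place and delivers the free, chelated 5-OH directly.

Key step: step 5

Assumption: the sense of induction in step 10 is assigned by analogy with rhodium-catalysed arylation of cyclic enones, where an (S)-biaryl diphosphine delivers the aryl group to the enone face that corresponds to 2S in a chromone; if a model chromone shows the opposite sense, the (R)-ligand is used.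

## Route

Step 1
Reactants: 1 2,6-dimethoxybenzene-1,4-diol
Product: 2 4-(benzyloxy)-2,6-dimethoxyphenol
Conditions: BnBr (1.0 equiv), K2CO3 (1.05 equiv), degassed acetone, 40 °C, Ar
Reagents that add atoms: benzyl bromide, BrCc1ccccc1
Why: Williamson etherification; the C4 hydroxyl has no ortho substituent and is the more acidic one (two meta methoxy groups), whereas the C1 hydroxyl is flanked by two methoxy groups, so one equivalent of halide should alkylate O4. Air is excluded because the hydroquinone is easily oxidised in base.

Step 2
Reactants: 2 4-(benzyloxy)-2,6-dimethoxyphenol; 3 methyl 4-fluorobenzoate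
Product: 4 methyl 4-[4-(benzyloxy)-2,6-dimethoxyphenoxy]benzoate
Conditions: Cs2CO3 (1.5 equiv), DMSO, 110 °C, Ar
Reagents that add atoms: none
Why: Nucleophilic aromatic substitution by addition–elimination; the para ester stabilises the anionic adduct and fluoride is the best leaving group for this mechanism. The electron-rich phenoxide is nucleophilic enough in DMSO despite its two ortho methoxy groups.

Step 3
Reactants: 5 4-methoxy-6-methyl-2H-pyran-2-one
Product: 6 4-methoxy-6-(2-oxopropyl)-2H-pyran-2-one
Conditions: LiN(i-Pr)2 (1.05 equiv), THF, −78 °C; MeC(O)N(OMe)Me (1.1 equiv), −78 to −20 °C; 1 M HCl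
Reagents that add atoms: N-methoxy-N-methylacetamide, CC(=O)N(C)OC
Why: Vinylogous deprotonation of the C6 methyl group gives an extended enolate that reacts at the exocyclic carbon; acylation with a Weinreb amide stops at the chelated tetrahedral adduct, so the more acidic ketone appears only on work-up and one equivalent of base suffices.

Step 4
Reactants: 6 4-methoxy-6-(2-oxopropyl)-2H-pyran-2-one; 4 methyl 4-[4-(benzyloxy)-2,6-dimethoxyphenoxy]benzoate
Product: 7 6-(4-{4-[4-(benzyloxy)-2,6-dimethoxyphenoxy]phenyl}-2,4-dioxobutyl)-4-methoxy-2H-pyran-2-one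
Conditions: 6 (2.0 equiv), LiN(i-Pr)2 (4.2 equiv), THF, −78 to −40 °C; 4 (1.0 equiv), −78 to 0 °C; 1 M HCl
Reagents that add atoms: none
Why: Terminal (gamma) acylation of a 1,3-dicarbonyl-type dianion: the first equivalent of base removes the proton between pyrone and ketone, the second the methyl proton, and the last-formed carbanion is the most nucleophilic. Ester 4 has no alpha hydrogen and cannot quench it; the second equivalent of dianion takes up the acidic proton of the product.

Step 5
Reactants: 7 6-(4-{4-[4-(benzyloxy)-2,6-dimethoxyphenoxy]phenyl}-2,4-dioxobutyl)-4-methoxy-2H-pyran-2-one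
Product: 9 1-{4-[4-(benzyloxy)-2,6-dimethoxyphenoxy]phenyl}-3-(2,6-dihydroxy-4-methoxyphenyl)propane-1,3-dione, via ring-opened methyl enoate 8 (not isolated)
Conditions: Mg(OMe)2 (8 equiv), MeOH–THF, reflux, N2; then 1 M HCl, 0 °C
Reagents that add atoms: none
Why: Mg(OMe)2 turns the 1,3-dicarbonyl units of 7 into magnesium chelates, and methoxide opens the lactone at the pyrone carbonyl to the (E)-beta-methoxy enoate 8, in which the ester and the chain are held cis by the geometry inherited from the ring. The carbanion at the methylene between the two chelated carbonyl groups (future C4a) attacks the ester carbonyl (future C5) in a 6-exo-trig Claisen closure, and loss of methoxide followed by enolisation makes ring A aromatic, which is irreversible. The closest known reaction type is the magnesium-alkoxide-mediated Claisen cyclisation of pyrone-masked 3,5,7-triketo esters to acylphloroglucinol monomethyl ethers. No stereocentre is formed. The selectivity needed is Claisen folding over the aldol folding in which the future C8 methylene attacks the aryl ketone carbon, also a six-membered closure, which would give a biaryl resorcinol. It is secured because the enol ether stops the ester alpha carbon from acting as a nucleophile, magnesium chelation places the charge on C4a and ties up the aryl ketone as an unreactive chelated enolate, and that ketone is further deactivated by its para aryloxy donor. The benzyl ether, the methyl ethers and the diaryl ether are inert to the alkoxide, and the two phenols of 9 are equivalent, so the later O1–C2 closure has no regiochemical issue.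

Step 6
Reactants: 9 1-{4-[4-(benzyloxy)-2,6-dimethoxyphenoxy]phenyl}-3-(2,6-dihydroxy-4-methoxyphenyl)propane-1,3-dione
Product: 10 2-{4-[4-(benzyloxy)-2,6-dimethoxyphenoxy]phenyl}-5-hydroxy-7-methoxy-4H-chromen-4-one
Conditions: TsOH·H2O (0.1 equiv), toluene, 80 °C
Reagents that add atoms: none
Why: Acid-catalysed cyclodehydration of an ortho-hydroxyaryl 1,3-diketone (the ring closure of the Baker–Venkataraman flavone synthesis): a phenol adds to the aryl ketone carbon and water is lost to give the gamma-pyrone. Either hydroxyl gives the same flavone, and the benzyl ether tolerates catalytic sulfonic acid.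

Step 7
Reactants: 10 2-{4-[4-(benzyloxy)-2,6-dimethoxyphenoxy]phenyl}-5-hydroxy-7-methoxy-4H-chromen-4-one
Product: 11 5-hydroxy-2-[4-(4-hydroxy-2,6-dimethoxyphenoxy)phenyl]-7-methoxy-4H-chromen-4-one
Conditions: H2 (1 atm), Pd/C (10%), THF–EtOAc, rt
Reagents that add atoms: none
Why: Hydrogenolysis of a benzyl aryl ether; the C2=C3 bond of the flavone is part of a vinylogous ester and is not reduced at atmospheric pressure, and methyl ethers and the diaryl ether are inert.

Step 8
Reactants: 11 5-hydroxy-2-[4-(4-hydroxy-2,6-dimethoxyphenoxy)phenyl]-7-methoxy-4H-chromen-4-one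
Product: 13 2-[4-(3-acetyl-4-hydroxy-2,6-dimethoxyphenoxy)phenyl]-5-hydroxy-7-methoxy-4H-chromen-4-one, via bis(difluoroboron) chelate 12 (not isolated)
Conditions: AcOH, BF3·OEt2 (5 equiv), 85 °C; then H2O–MeOH, 60 °C
Reagents that add atoms: acetic acid, CC(=O)O
Why: BF3-mediated ortho C-acetylation of a phenol (O-acetylation and Fries-type migration, or direct Friedel–Crafts attack); the position is ortho to OH, ortho to one OMe and para to the other, and the two ortho carbons are equivalent. The flavone is deactivated as its own BF2 chelate, and the chelates are hydrolysed on aqueous work-up.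

Step 9
Reactants: 13 2-[4-(3-acetyl-4-hydroxy-2,6-dimethoxyphenoxy)phenyl]-5-hydroxy-7-methoxy-4H-chromen-4-one
Product: 15 6-[4-(5-hydroxy-7-methoxy-4-oxo-4H-chromen-2-yl)phenoxy]-5,7-dimethoxy-4H-chromen-4-one, via enaminone 14 (not isolated)
Conditions: Me2NCH(OMe)2 (3 equiv), toluene, 95 °C; then AcOH, 80 °C
Reagents that add atoms: N,N-dimethylformamide dimethyl acetal, COC(OC)N(C)C
Why: Enaminone chromone synthesis: the amide acetal condenses with the acetyl methyl group, and in acid the ortho hydroxyl adds to the beta carbon and expels dimethylamine. Only one hydroxyl flanks the acyl group, so the ring closes in one direction and the bridge oxygen ends at C6.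

Step 10
Reactants: 15 6-[4-(5-hydroxy-7-methoxy-4-oxo-4H-chromen-2-yl)phenoxy]-5,7-dimethoxy-4H-chromen-4-one; 16 [4-(benzyloxy)phenyl]boronic acid
Product: 17 (2S)-2-[4-(benzyloxy)phenyl]-6-[4-(5-hydroxy-7-methoxy-4-oxo-4H-chromen-2-yl)phenoxy]-5,7-dimethoxy-2,3-dihydro-4H-chromen-4-one
Conditions: 16 (3 equiv), [Rh(OH)(cod)]2 (3 mol %), (S)-6,6'-dimethoxy-2,2'-bis[bis(3,4,5-trifluorophenyl)phosphino]-1,1'-biphenyl (7 mol %), toluene–H2O 10:1, 40 °C
Reagents that add atoms: none
Why: Hayashi–Miyaura conjugate addition to a chromone: transmetalation gives an aryl–rhodium species, C2=C3 of 15 inserts with the aryl delivered to the face chosen by the C2-symmetric electron-poor diphosphine (this sets 2S), and water protonates the rhodium enolate. The 2-aryl enone of the flavone unit would have to form a quaternary centre and is left alone, and no base is present to equilibrate the new centre.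

Step 11
Reactants: 17 (2S)-2-[4-(benzyloxy)phenyl]-6-[4-(5-hydroxy-7-methoxy-4-oxo-4H-chromen-2-yl)phenoxy]-5,7-dimethoxy-2,3-dihydro-4H-chromen-4-one
Product: 18 (2S)-5-hydroxy-6-[4-(5-hydroxy-7-methoxy-4-oxo-4H-chromen-2-yl)phenoxy]-2-(4-hydroxyphenyl)-7-methoxy-2,3-dihydro-4H-chromen-4-one
Conditions: BCl3 (6 equiv), C6HMe5 (4 equiv), CH2Cl2, −78 to 0 °C; then H2O
Reagents that add atoms: none
Why: Chelation-directed dealkylation: BCl3 bound to C4=O is also held by the peri 5-OMe oxygen, so chloride removes that methyl group only, while the two C7 methoxy groups and the diaryl ether have no such chelate. The benzyl ether is cleaved at low temperature and its cation is trapped by pentamethylbenzene (Friedel–Crafts scavenging), and C2 takes no part.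

## Compound list

1 | 2,6-dimethoxybenzene-1,4-diol | COc1cc(O)cc(OC)c1O | starting material
2 | 4-(benzyloxy)-2,6-dimethoxyphenol | COc1cc(OCc2ccccc2)cc(OC)c1O | intermediate
3 | methyl 4-fluorobenzoate | COC(=O)c1ccc(F)cc1 | starting material
4 | methyl 4-[4-(benzyloxy)-2,6-dimethoxyphenoxy]benzoate | COC(=O)c1ccc(Oc2c(OC)cc(OCc3ccccc3)cc2OC)cc1 | intermediate
5 | 4-methoxy-6-methyl-2H-pyran-2-one | COc1cc(C)oc(=O)c1 | starting material
6 | 4-methoxy-6-(2-oxopropyl)-2H-pyran-2-one | COc1cc(CC(C)=O)oc(=O)c1 | intermediate
7 | 6-(4-{4-[4-(benzyloxy)-2,6-dimethoxyphenoxy]phenyl}-2,4-dioxobutyl)-4-methoxy-2H-pyran-2-one | COc1cc(=O)oc(CC(=O)CC(=O)c2ccc(Oc3c(OC)cc(OCc4ccccc4)cc3OC)cc2)c1 | intermediate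
8 | methyl (2E)-9-{4-[4-(benzyloxy)-2,6-dimethoxyphenoxy]phenyl}-3-methoxy-5,7,9-trioxonon-2-enoate | COC(=O)/C=C(/OC)CC(=O)CC(=O)CC(=O)c1ccc(Oc2c(OC)cc(OCc3ccccc3)cc2OC)cc1 | intermediate (not isolated)
9 | 1-{4-[4-(benzyloxy)-2,6-dimethoxyphenoxy]phenyl}-3-(2,6-dihydroxy-4-methoxyphenyl)propane-1,3-dione | COc1cc(O)c(C(=O)CC(=O)c2ccc(Oc3c(OC)cc(OCc4ccccc4)cc3OC)cc2)c(O)c1 | intermediate
10 | 2-{4-[4-(benzyloxy)-2,6-dimethoxyphenoxy]phenyl}-5-hydroxy-7-methoxy-4H-chromen-4-one | COc1cc(O)c2c(=O)cc(-c3ccc(Oc4c(OC)cc(OCc5ccccc5)cc4OC)cc3)oc2c1 | intermediate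
11 | 5-hydroxy-2-[4-(4-hydroxy-2,6-dimethoxyphenoxy)phenyl]-7-methoxy-4H-chromen-4-one | COc1cc(O)c2c(=O)cc(-c3ccc(Oc4c(OC)cc(O)cc4OC)cc3)oc2c1 | intermediate
12 | bis(difluoroboron) chelate of 13 (one BF2 bridging O5 and the C4 carbonyl oxygen of the flavone, one bridging the phenol oxygen and the acetyl oxygen) | COc1cc2O[B-](F)(F)[O+]=C3C=C(c4ccc(Oc5c(OC)cc6O[B-](F)(F)[O+]=C(C)c6c5OC)cc4)Oc(c1)c23 | intermediate (not isolated)
13 | 2-[4-(3-acetyl-4-hydroxy-2,6-dimethoxyphenoxy)phenyl]-5-hydroxy-7-methoxy-4H-chromen-4-one | COc1cc(O)c2c(=O)cc(-c3ccc(Oc4c(OC)cc(O)c(C(C)=O)c4OC)cc3)oc2c1 | intermediate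
14 | 2-[4-(3-[(2E)-3-(dimethylamino)prop-2-enoyl]-4-hydroxy-2,6-dimethoxyphenoxy)phenyl]-5-hydroxy-7-methoxy-4H-chromen-4-one | COc1cc(O)c2c(=O)cc(-c3ccc(Oc4c(OC)cc(O)c(C(=O)/C=C/N(C)C)c4OC)cc3)oc2c1 | intermediate (not isolated)
15 | 6-[4-(5-hydroxy-7-methoxy-4-oxo-4H-chromen-2-yl)phenoxy]-5,7-dimethoxy-4H-chromen-4-one | COc1cc(O)c2c(=O)cc(-c3ccc(Oc4c(OC)cc5occc(=O)c5c4OC)cc3)oc2c1 | intermediate
16 | [4-(benzyloxy)phenyl]boronic acid | OB(O)c1ccc(OCc2ccccc2)cc1 | starting material
17 | (2S)-2-[4-(benzyloxy)phenyl]-6-[4-(5-hydroxy-7-methoxy-4-oxo-4H-chromen-2-yl)phenoxy]-5,7-dimethoxy-2,3-dihydro-4H-chromen-4-one | COc1cc(O)c2c(=O)cc(-c3ccc(Oc4c(OC)cc5c(c4OC)C(=O)C[C@@H](c4ccc(OCc6ccccc6)cc4)O5)cc3)oc2c1 | intermediate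
18 | (2S)-5-hydroxy-6-[4-(5-hydroxy-7-methoxy-4-oxo-4H-chromen-2-yl)phenoxy]-2-(4-hydroxyphenyl)-7-methoxy-2,3-dihydro-4H-chromen-4-one (CNP0202121.1) | COc1cc(O)c2c(=O)cc(-c3ccc(Oc4c(OC)cc5c(c4O)C(=O)C[C@@H](c4ccc(O)cc4)O5)cc3)oc2c1 | target

## Step count and least certain steps

Total: 11 steps. Longest linear sequence: 10 steps (steps 1, 2, 4, 5, 6, 7, 8, 9, 10, 11); step 3 is a one-step side branch.

**Step 5 (key step).** The most likely failure is misfolding or fragmentation: if the enolates are not fully held as magnesium chelates, the chain can close by the aldol mode onto the aryl ketone, or methoxide can cleave the 1,3,5-tricarbonyl chain by retro-Claisen reaction after the lactone has opened. Fallback, from 4 back to 9: ester 4 is saponified (LiOH, THF–H2O) to 4-[4-(benzyloxy)-2,6-dimethoxyphenoxy]benzoic acid F1 and converted with oxalyl chloride into 4-[4-(benzyloxy)-2,6-dimethoxyphenoxy]benzoyl chloride F2. F2 is added to commercial 2',6'-dihydroxy-4'-methoxyacetophenone that has been deprotonated with LiN(SiMe3)2 (4 equiv, THF, −78 °C to rt). C-aroylation of the enolate, or O-aroylation followed by Baker–Venkataraman migration under the excess base, should give 9, and the route continues with step 6.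

**Step 4.** The ester reacts slowly with the dianion, so proton transfer from the acidic product, self-condensation of the dianion or attack on the pyrone ring may use it up; the second deprotonation may also be incomplete. Fallback, from 2 and 6 back to 7: phenol 2 displaces fluoride from 4-fluorobenzaldehyde (K2CO3, DMF, 100 °C) to give 4-[4-(benzyloxy)-2,6-dimethoxyphenoxy]benzaldehyde F3. The dianion of 6 adds to F3 at −78 °C, where an aldehyde reacts within minutes and the aldolate is not acidic, to give racemic 6-(4-{4-[4-(benzyloxy)-2,6-dimethoxyphenoxy]phenyl}-4-hydroxy-2-oxobutyl)-4-methoxy-2H-pyran-2-one F4. Oxidation of the benzylic alcohol with Dess–Martin periodinane should give 7.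

**Step 10.** Insertion into an electron-rich 5,6,7-trioxygenated chromone may be slow, so protodeboronation of 16 can outrun it. Beta-elimination of the ring oxygen from the rhodium enolate would open the ring to a chalcone that recloses without control, which would erode the enantiomeric purity; the facial selectivity on this crowded substrate is also untested. Fallback, from 13 back to 17: Claisen–Schmidt condensation of 13 with 4-(benzyloxy)benzaldehyde (KOH, EtOH, rt) gives the chalcone 2-[4-(3-{(2E)-3-[4-(benzyloxy)phenyl]prop-2-enoyl}-4-hydroxy-2,6-dimethoxyphenoxy)phenyl]-5-hydroxy-7-methoxy-4H-chromen-4-one F5. Ring closure with NaOAc in hot EtOH gives the racemic flavanone 2-[4-(benzyloxy)phenyl]-6-[4-(5-hydroxy-7-methoxy-4-oxo-4H-chromen-2-yl)phenoxy]-5,7-dimethoxy-2,3-dihydro-4H-chromen-4-one F6. Preparative chromatography on a cellulose carbamate chiral phase then separates the 2S enantiomer, which is 17.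

**Step 11.** The configuration may erode through Lewis-acid-assisted ionisation of the benzylic C2–O1 bond (the para oxygen on ring B stabilises the cation) or through ring opening and reclosure; a methoxy group other than the peri one may also be cleaved if the mixture is warmed too far. Fallback, from 15 to 18: the demethylation is done before the stereocentre exists. BCl3 (CH2Cl2, 0 °C) converts 15 into 5-hydroxy-6-[4-(5-hydroxy-7-methoxy-4-oxo-4H-chromen-2-yl)phenoxy]-7-methoxy-4H-chromen-4-one F7. The rhodium-catalysed addition of 16 under the conditions of step 10 gives (2S)-2-[4-(benzyloxy)phenyl]-5-hydroxy-6-[4-(5-hydroxy-7-methoxy-4-oxo-4H-chromen-2-yl)phenoxy]-7-methoxy-2,3-dihydro-4H-chromen-4-one F8, and neutral hydrogenolysis (H2, Pd/C, EtOAc) gives 18.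

**Step 2.** Fluoride displacement activated only by an ester may be slow with the doubly ortho-substituted phenoxide, and at the temperature then needed the methyl ester can be cleaved and the electron-rich phenoxide oxidised. Fallback, from 2 back to 4: copper-catalysed Ullmann etherification of 2 with methyl 4-iodobenzoate (CuI, picolinic acid, K3PO4, DMSO, 90 °C) gives 4 directly; this fallback makes no new compound (F0).

## Further compounds

F1 | step 5 | 4-[4-(benzyloxy)-2,6-dimethoxyphenoxy]benzoic acid | OC(=O)c1ccc(Oc2c(OC)cc(OCc3ccccc3)cc2OC)cc1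
F2 | step 5 | 4-[4-(benzyloxy)-2,6-dimethoxyphenoxy]benzoyl chloride | O=C(Cl)c1ccc(Oc2c(OC)cc(OCc3ccccc3)cc2OC)cc1
F3 | step 4 | 4-[4-(benzyloxy)-2,6-dimethoxyphenoxy]benzaldehyde | O=Cc1ccc(Oc2c(OC)cc(OCc3ccccc3)cc2OC)cc1
F4 | step 4 | 6-(4-{4-[4-(benzyloxy)-2,6-dimethoxyphenoxy]phenyl}-4-hydroxy-2-oxobutyl)-4-methoxy-2H-pyran-2-one (racemic) | COc1cc(=O)oc(CC(=O)CC(O)c2ccc(Oc3c(OC)cc(OCc4ccccc4)cc3OC)cc2)c1
F5 | step 10 | 2-[4-(3-{(2E)-3-[4-(benzyloxy)phenyl]prop-2-enoyl}-4-hydroxy-2,6-dimethoxyphenoxy)phenyl]-5-hydroxy-7-methoxy-4H-chromen-4-one | COc1cc(O)c2c(=O)cc(-c3ccc(Oc4c(OC)cc(O)c(C(=O)/C=C/c5ccc(OCc6ccccc6)cc5)c4OC)cc3)oc2c1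
F6 | step 10 | 2-[4-(benzyloxy)phenyl]-6-[4-(5-hydroxy-7-methoxy-4-oxo-4H-chromen-2-yl)phenoxy]-5,7-dimethoxy-2,3-dihydro-4H-chromen-4-one (racemic) | COc1cc(O)c2c(=O)cc(-c3ccc(Oc4c(OC)cc5c(c4OC)C(=O)CC(c4ccc(OCc6ccccc6)cc4)O5)cc3)oc2c1
F7 | step 11 | 5-hydroxy-6-[4-(5-hydroxy-7-methoxy-4-oxo-4H-chromen-2-yl)phenoxy]-7-methoxy-4H-chromen-4-one | COc1cc(O)c2c(=O)cc(-c3ccc(Oc4c(OC)cc5occc(=O)c5c4O)cc3)oc2c1
F8 | step 11 | (2S)-2-[4-(benzyloxy)phenyl]-5-hydroxy-6-[4-(5-hydroxy-7-methoxy-4-oxo-4H-chromen-2-yl)phenoxy]-7-methoxy-2,3-dihydro-4H-chromen-4-one | COc1cc(O)c2c(=O)cc(-c3ccc(Oc4c(OC)cc5c(c4O)C(=O)C[C@@H](c4ccc(OCc6ccccc6)cc4)O5)cc3)oc2c1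
F0 | step 2 | none | none
A1 | alternative 1 | (2S)-2-[4-(acetyloxy)phenyl]-6-{4-[5-(benzyloxy)-7-methoxy-4-oxo-4H-chromen-2-yl]phenoxy}-5,7-dimethoxy-2,3-dihydro-4H-chromen-4-one | COc1cc(OCc2ccccc2)c2c(=O)cc(-c3ccc(Oc4c(OC)cc5c(c4OC)C(=O)C[C@@H](c4ccc(OC(C)=O)cc4)O5)cc3)oc2c1
A2 | alternative 1 | (3S)-3-[4-(acetyloxy)phenyl]-3-(4-{4-[5-(benzyloxy)-7-methoxy-4-oxo-4H-chromen-2-yl]phenoxy}-3,5-dimethoxyphenoxy)propanoic acid | COc1cc(OCc2ccccc2)c2c(=O)cc(-c3ccc(Oc4c(OC)cc(O[C@@H](CC(=O)O)c5ccc(OC(C)=O)cc5)cc4OC)cc3)oc2c1
A3 | alternative 2 | 2-[4-(2,4-dihydroxy-6-methoxy-3-{(2E)-3-[4-(methoxymethoxy)phenyl]prop-2-enoyl}phenoxy)phenyl]-5-hydroxy-7-methoxy-4H-chromen-4-one | COc1cc(O)c2c(=O)cc(-c3ccc(Oc4c(OC)cc(O)c(C(=O)/C=C/c5ccc(OCOC)cc5)c4O)cc3)oc2c1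
A4 | alternative 2 | 3-[4-(5-hydroxy-7-methoxy-4-oxo-4H-chromen-2-yl)phenoxy]-4-methoxy-6-{(3E)-4-[4-(methoxymethoxy)phenyl]-2-oxobut-3-en-1-yl}-2H-pyran-2-one | COc1cc(O)c2c(=O)cc(-c3ccc(Oc4c(OC)cc(CC(=O)/C=C/c5ccc(OCOC)cc5)oc4=O)cc3)oc2c1
A5 | alternative 3 | 5-(benzyloxy)-2-{4-[4-(benzyloxy)-2,6-dimethoxyphenoxy]phenyl}-7-methoxy-4H-chromen-4-one | COc1cc(OCc2ccccc2)c2c(=O)cc(-c3ccc(Oc4c(OC)cc(OCc5ccccc5)cc4OC)cc3)oc2c1
A6 | alternative 3 | 3-(benzyloxy)-5-methoxybenzyne (3-(benzyloxy)-5-methoxy-1,2-didehydrobenzene) | COC1=CC#CC(OCc2ccccc2)=C1
A7 | alternative 3 | 3-{4-[4-(benzyloxy)-2,6-dimethoxyphenoxy]phenyl}prop-2-ynoic acid | OC(=O)C#Cc1ccc(Oc2c(OC)cc(OCc3ccccc3)cc2OC)cc1
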